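**Retrosynthetic overview**

1. Both C6–C3 halves come from one aldehyde: 5-hydroxyvanillin 1 and formyl ylide 2 give catechol enal 3, used as such for ring A and, after capping to 4, as the precursor of ring B.
2. All chirality is installed once, on 4: asymmetric epoxidation–reduction (via 5) to trans-epoxy alcohol 6, then epoxy chloride 7.
3. Key disconnection: both alkyl C–O bonds of the dioxane, C7–O3 and C8–O4 (C7 benzylic, C8 bearing C9H2OH; O3/O4 = ring A oxygens meta/para to the propenal chain), made from 7 and the dianion of 3 in one flask.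
4. Ring order in that flask: the old oxirane opens at C7 (8), a new terminal oxirane closes on C9 (9), then the 1,4-dioxane closes at C8 (10); two rings are made in one operation, with double inversion, giving trans.
5. Final disconnection: the two aryl MOM ethers of 10, removed to reveal the catechol of target 11.

Assumption: the target SMILES is read as the (2R,3R)-trans-2,3-dihydro-1,4-benzodioxine (C7 R, C8 R); 1 and 2 are taken as catalogue materials.

**Route**

Step 1
Reactants: 1 3,4-dihydroxy-5-methoxybenzaldehyde (5-hydroxyvanillin); 2 (triphenylphosphoranylidene)acetaldehyde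
Product: 3 (2E)-3-(3,4-dihydroxy-5-methoxyphenyl)prop-2-enal
Conditions: 2 (1.15 equiv), 1,4-dioxane, 90 °C, N2
Reagents that add atoms: none
Why: Wittig olefination with the stabilised formyl ylide is E-selective and the weakly basic ylide tolerates the free catechol, so only the aldehyde is homologated by two carbons.

Step 2
Reactants: 3 (2E)-3-(3,4-dihydroxy-5-methoxyphenyl)prop-2-enal
Product: 4 (2E)-3-[3-methoxy-4,5-bis(methoxymethoxy)phenyl]prop-2-enal
Conditions: MOMCl (3 equiv), iPr2NEt (4 equiv), CH2Cl2, 0 °C → rt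
Reagents that add atoms: chloromethyl methyl ether COCCl
Why: O-alkylation of both phenols (MOM ether formation) makes ring B inert to peroxide, hydride, chlorination and the strong base of step 5, while the enal is untouched by the hindered amine.

Step 3
Reactants: 4 (2E)-3-[3-methoxy-4,5-bis(methoxymethoxy)phenyl]prop-2-enal
Product: 6 [(2S,3S)-3-[3-methoxy-4,5-bis(methoxymethoxy)phenyl]oxiran-2-yl]methanol, via epoxy aldehyde 5 (not isolated)
Conditions: (R)-2-[bis(3,5-bis(trifluoromethyl)phenyl)(trimethylsilyloxy)methyl]pyrrolidine (10 mol %), 35% aq. H2O2 (1.3 equiv), CH2Cl2, rt; then MeOH, NaBH4, 0 °C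
Reagents that add atoms: hydrogen peroxide OO
Why: Iminium-catalysed nucleophilic epoxidation of the enal (Jørgensen epoxidation), in which the bulky (R)-diarylprolinol silyl ether blocks one face of the E-iminium so that hydroperoxide adds to one face of C7 and closes to the trans (2R,3S)-epoxy aldehyde 5, is followed by in-flask borohydride reduction to the epoxy alcohol, whose (2S,3S) label reflects only a priority change at C2.

Step 4
Reactants: 6 [(2S,3S)-3-[3-methoxy-4,5-bis(methoxymethoxy)phenyl]oxiran-2-yl]methanol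
Product: 7 (2R,3S)-2-(chloromethyl)-3-[3-methoxy-4,5-bis(methoxymethoxy)phenyl]oxirane
Conditions: PPh3, N-chlorosuccinimide, NaHCO3, THF, 0 °C → rt
Reagents that add atoms: N-chlorosuccinimide O=C1CCC(=O)N1Cl
Why: Appel-type chlorination through an alkoxyphosphonium ion replaces only the primary hydroxyl under neutral buffered conditions and leaves both oxirane centres untouched (C2 becomes R only because CH2Cl outranks C3).

Step 5
Reactants: 7 (2R,3S)-2-(chloromethyl)-3-[3-methoxy-4,5-bis(methoxymethoxy)phenyl]oxirane; 3 (2E)-3-(3,4-dihydroxy-5-methoxyphenyl)prop-2-enal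
Product: 10 (2E)-3-[(2R,3R)-2-(hydroxymethyl)-8-methoxy-3-[3-methoxy-4,5-bis(methoxymethoxy)phenyl]-2,3-dihydro-1,4-benzodioxin-6-yl]prop-2-enal, via chlorohydrin aryl ether 8 (not isolated), via terminal epoxide 9 (not isolated)
Conditions: 3 (1.0 equiv), NaH (2.05 equiv), DMF, 0 °C; then 7 (1.05 equiv), 25 → 65 °C; H2O quench
Reagents that add atoms: none
Why: Proposed new method: a 3-aryl-epichlorohydrin version of the classical catechol–epichlorohydrin benzodioxane synthesis (closest known reaction type: phenoxide epoxide opening, chlorohydrin-to-epoxide closure, then 6-exo-tet phenoxide epoxide opening), in which the more basic, unhindered O3 phenoxide of the dianion opens the oxirane at the aryl-activated benzylic C7 with inversion, the freed C8 alkoxide expels chloride to give terminal epoxide 9 with retention at C8, and the remaining O4 phenoxide opens 9 at C8 in the 6-exo mode with inversion, so the trans-(2R,3S) epoxide is translated by double inversion into the trans-(2R,3R) dioxane and the CH2OH group is released.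

Step 6
Reactants: 10 (2E)-3-[(2R,3R)-2-(hydroxymethyl)-8-methoxy-3-[3-methoxy-4,5-bis(methoxymethoxy)phenyl]-2,3-dihydro-1,4-benzodioxin-6-yl]prop-2-enal
Product: 11 (2E)-3-[(2R,3R)-3-(3,4-dihydroxy-5-methoxyphenyl)-2-(hydroxymethyl)-8-methoxy-2,3-dihydro-1,4-benzodioxin-6-yl]prop-2-enal
Conditions: 2 M aq. HCl, THF, 45 °C, N2
Reagents that add atoms: none
Why: Acid-catalysed acetal hydrolysis removes both aryl MOM ethers without harming the enal, the primary alcohol or the dioxane, and C8 is not epimerisable under these conditions (a minor cis isomer, epimeric at the p-hydroxybenzylic C7, would drift to the diequatorial trans compound on longer acid exposure).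

**Compound list**

1 | 3,4-dihydroxy-5-methoxybenzaldehyde (5-hydroxyvanillin) | COc1cc(C=O)cc(O)c1O | starting material
2 | (triphenylphosphoranylidene)acetaldehyde | O=CC=P(c1ccccc1)(c1ccccc1)c1ccccc1 | starting material
3 | (2E)-3-(3,4-dihydroxy-5-methoxyphenyl)prop-2-enal | COc1cc(/C=C/C=O)cc(O)c1O | intermediate
4 | (2E)-3-[3-methoxy-4,5-bis(methoxymethoxy)phenyl]prop-2-enal | COc1cc(/C=C/C=O)cc(OCOC)c1OCOC | intermediate
5 | (2R,3S)-3-[3-methoxy-4,5-bis(methoxymethoxy)phenyl]oxirane-2-carbaldehyde | COc1cc([C@@H]2O[C@H]2C=O)cc(OCOC)c1OCOC | intermediate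
6 | [(2S,3S)-3-[3-methoxy-4,5-bis(methoxymethoxy)phenyl]oxiran-2-yl]methanol | COc1cc([C@@H]2O[C@H]2CO)cc(OCOC)c1OCOC | intermediate
7 | (2R,3S)-2-(chloromethyl)-3-[3-methoxy-4,5-bis(methoxymethoxy)phenyl]oxirane | COc1cc([C@@H]2O[C@H]2CCl)cc(OCOC)c1OCOC | intermediate
8 | (2E)-3-[3-[(1R,2R)-3-chloro-2-hydroxy-1-[3-methoxy-4,5-bis(methoxymethoxy)phenyl]propoxy]-4-hydroxy-5-methoxyphenyl]prop-2-enal (disodium salt in the flask) | COc1cc([C@@H](Oc2cc(/C=C/C=O)cc(OC)c2O)[C@@H](O)CCl)cc(OCOC)c1OCOC | intermediate
9 | (2E)-3-[4-hydroxy-3-methoxy-5-[(R)-[3-methoxy-4,5-bis(methoxymethoxy)phenyl][(2S)-oxiran-2-yl]methoxy]phenyl]prop-2-enal (sodium phenoxide in the flask) | COc1cc([C@@H](Oc2cc(/C=C/C=O)cc(OC)c2O)[C@@H]2CO2)cc(OCOC)c1OCOC | intermediate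
10 | (2E)-3-[(2R,3R)-2-(hydroxymethyl)-8-methoxy-3-[3-methoxy-4,5-bis(methoxymethoxy)phenyl]-2,3-dihydro-1,4-benzodioxin-6-yl]prop-2-enal | COc1cc([C@H]2Oc3cc(/C=C/C=O)cc(OC)c3O[C@@H]2CO)cc(OCOC)c1OCOC | intermediate
11 | (2E)-3-[(2R,3R)-3-(3,4-dihydroxy-5-methoxyphenyl)-2-(hydroxymethyl)-8-methoxy-2,3-dihydro-1,4-benzodioxin-6-yl]prop-2-enal | COc1cc([C@H]2Oc3cc(/C=C/C=O)cc(OC)c3O[C@@H]2CO)cc(O)c1O | target

**Count and risks**

Total step count: 6. Longest linear sequence: 6 (1 → 3 → 4 → 6 → 7 → 10 → 11; 3 re-enters as the second reactant of step 5).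

Most likely to fail, in order:

Step 5 (the epoxide relay). Three things can go wrong: the O3 phenoxide may displace the C9 chloride instead of opening at C7, the final closure may go 7-endo at C9, or C7 may partly ionise. The fallback sets out from 6 and comes back at 11, and it also bypasses chloride 7. Alcohol 6 is tritylated (TrCl, Et3N, 4-(dimethylamino)pyridine, CH2Cl2) to the epoxy trityl ether F1, so that C9 can no longer act as an electrophile. The dianion of 3 (NaH, DMF, 50 °C) opens F1 at C7 with inversion to the phenol–secondary alcohol F2. An intramolecular Mitsunobu etherification (PPh3, DIAD, THF, 0 °C → rt) between the acidic O4–H and the C8 hydroxyl can close only the six-membered ring, with inversion at C8, and gives the trityl-protected benzodioxane F3 with the same (2R,3R) configuration as 10. 2 M HCl in THF then removes the trityl and both MOM groups to give 11. This costs two more operations but removes the regiochemical ambiguities.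

Step 3 (organocatalytic epoxidation of an electron-rich enal; the epoxy aldehyde is labile and conjugate addition of peroxide may be slow). The fallback sets out from 4 and comes back at 6. Luche reduction (NaBH4, CeCl3·7H2O, MeOH, 0 °C) gives the cinnamyl alcohol F4. Sharpless asymmetric epoxidation (Ti(OiPr)4 10 mol %, L-(+)-diethyl tartrate 12 mol %, tBuOOH, 4 Å molecular sieves, CH2Cl2, −20 °C), a tartrate-controlled directed epoxidation of the allylic alcohol, then delivers 6 with the same (2S,3S) sense.

Step 1 (Wittig on a phenoxide-deactivated, unprotected catechol aldehyde; sluggish reaction and over-homologation to the dienal are possible). The fallback sets out from 1 and comes back at 4 and at 3. Aldehyde 1 is first capped (MOMCl, iPr2NEt, CH2Cl2) to the bis-MOM aldehyde F5, an ordinary alkoxybenzaldehyde that is olefinated with 2 (toluene, 90 °C) directly to 4. The catechol enal 3 needed for step 5 is then released from one portion of 4 with 2 M HCl in THF.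

Further compounds
F1 | step 5 | (2S,3S)-2-[3-methoxy-4,5-bis(methoxymethoxy)phenyl]-3-[(triphenylmethoxy)methyl]oxirane | COc1cc([C@@H]2O[C@H]2COC(c2ccccc2)(c2ccccc2)c2ccccc2)cc(OCOC)c1OCOC
F2 | step 5 | (2E)-3-[4-hydroxy-3-[(1R,2S)-2-hydroxy-1-[3-methoxy-4,5-bis(methoxymethoxy)phenyl]-3-(triphenylmethoxy)propoxy]-5-methoxyphenyl]prop-2-enal | COc1cc([C@@H](Oc2cc(/C=C/C=O)cc(OC)c2O)[C@@H](O)COC(c2ccccc2)(c2ccccc2)c2ccccc2)cc(OCOC)c1OCOC
F3 | step 5 | (2E)-3-[(2R,3R)-8-methoxy-3-[3-methoxy-4,5-bis(methoxymethoxy)phenyl]-2-[(triphenylmethoxy)methyl]-2,3-dihydro-1,4-benzodioxin-6-yl]prop-2-enal | COc1cc([C@H]2Oc3cc(/C=C/C=O)cc(OC)c3O[C@@H]2COC(c2ccccc2)(c2ccccc2)c2ccccc2)cc(OCOC)c1OCOC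
F4 | step 3 | (2E)-3-[3-methoxy-4,5-bis(methoxymethoxy)phenyl]prop-2-en-1-ol | COc1cc(/C=C/CO)cc(OCOC)c1OCOC
F5 | step 1 | 3-methoxy-4,5-bis(methoxymethoxy)benzaldehyde | COc1cc(C=O)cc(OCOC)c1OCOC
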